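**Retrosynthetic overview**
1. Target 18 ⇐ triacetate 17 (hydrogenolysis of two benzyl ethers and of a temporary benzylic C4–OAc) ⇐ triol 16 ⇐ cycloadduct 15 (LiAlH4 cleavage of two acyl sultams).
2. Key disconnection: ring B (C1–C2–C3–C4–C4a–C8a) is a cyclohexene fused to aromatic ring A across C4a–C8a, with C1 and C4 both benzylic. Cutting C1–C2 and C3–C4 therefore gives the o-quinodimethane of ring A plus an E-alkene (2,3-trans ⇒ fumaroyl) that carries C2 and C3.
3. Enabling feature: C4 is a CH2 para to the C7 oxygen, so it can enter as the CH(OH) terminus of a photoenol. The precursor is aldehyde 9, a 2-benzylbenzaldehyde whose benzyl carbon becomes C1 with ring C attached; the extra C4 oxygen steers the endo mode and is deleted at the end.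
4. 9 ⇐ bromide 7 ⇐ benzhydrol 6 ⇐ aldehyde 2 + aryl bromide 4; dienophile 13 ⇐ sultam 10 + fumaryl chloride 11.
5. Ring order: rings A and C are bought as arenes; ring B is the only ring made, in the key step, together with the stereocentres C1, C2 and C3.

Key step: step 7

Assumption: the uncatalysed Diels–Alder reaction of the fumaroyl diimide of (2R)-bornane-10,2-sultam is taken to occur on the Cα-re face at both alkene carbons, the usual topicity of N-enoyl derivatives of this sultam, which gives the C2/C3 configuration of the target; the antipodal sultam is equally available should the sense prove opposite.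

**Step 1**
Reactants: 1 2-bromo-5-hydroxy-4-methoxybenzaldehyde
Product: 2 5-(benzyloxy)-2-bromo-4-methoxybenzaldehyde
Conditions: BnBr, K2CO3, DMF, 60 °C
Reagents that add atoms: benzyl bromide, BrCc1ccccc1
Why: Williamson ether synthesis on the phenoxide masks the future C7 phenol as a benzyl ether that lasts until the final hydrogenolysis.

**Step 2**
Reactants: 3 4-bromo-2,6-dimethoxyphenol
Product: 4 2-(benzyloxy)-5-bromo-1,3-dimethoxybenzene
Conditions: BnBr, K2CO3, DMF, 60 °C
Reagents that add atoms: benzyl bromide, BrCc1ccccc1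
Why: Williamson ether synthesis protects the ring C phenol and leaves the aryl bromide for metalation.

**Step 3**
Reactants: 4 2-(benzyloxy)-5-bromo-1,3-dimethoxybenzene; 2 5-(benzyloxy)-2-bromo-4-methoxybenzaldehyde
Product: 6 racemic [5-(benzyloxy)-2-bromo-4-methoxyphenyl][4-(benzyloxy)-3,5-dimethoxyphenyl]methanol, via arylmagnesium bromide 5 (not isolated)
Conditions: Mg, I2 (cat.), THF, 45 °C; then 2, 0 to 20 °C; H2O
Reagents that add atoms: none
Why: Grignard addition to the aldehyde should be much faster than any exchange at the aryl bromide of 2; the carbinol centre is formed racemic and is erased in step 4.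

**Step 4**
Reactants: 6 racemic [5-(benzyloxy)-2-bromo-4-methoxyphenyl][4-(benzyloxy)-3,5-dimethoxyphenyl]methanol
Product: 7 2-(benzyloxy)-5-[5-(benzyloxy)-2-bromo-4-methoxybenzyl]-1,3-dimethoxybenzene
Conditions: Et3SiH, CF3CO2H, CH2Cl2, 0 °C
Reagents that add atoms: none
Why: Ionic hydrogenation: the doubly benzylic alcohol ionises to a cation stabilised by the para alkoxy groups and is trapped by silane hydride, which should leave the aryl bromide and benzyl ethers intact.

**Step 5**
Reactants: 7 2-(benzyloxy)-5-[5-(benzyloxy)-2-bromo-4-methoxybenzyl]-1,3-dimethoxybenzene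
Product: 9 4-(benzyloxy)-2-[4-(benzyloxy)-3,5-dimethoxybenzyl]-5-methoxybenzaldehyde, via aryllithium 8 (not isolated)
Conditions: n-BuLi, THF, −78 °C; then DMF, −78 to 0 °C; H2O
Reagents that add atoms: N,N-dimethylformamide, CN(C)C=O
Why: Bromine–lithium exchange followed by Bouveault formylation places the aldehyde ortho to the diarylmethane CH2, which should not be deprotonated at −78 °C.

**Step 6**
Reactants: 10 (2R)-bornane-10,2-sultam (2 equiv); 11 fumaryl chloride
Product: 13 N,N'-fumaroylbis[(2R)-bornane-10,2-sultam], via sodium sultamide 12 (not isolated)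
Conditions: NaH, THF, 0 °C; then 11 (0.5 equiv), 0 to 20 °C
Reagents that add atoms: none
Why: N-acylation of the sultam anion by the diacid chloride should give the crystalline C2-symmetric E-diimide with the alkene geometry unchanged.

**Step 7**
Reactants: 9 4-(benzyloxy)-2-[4-(benzyloxy)-3,5-dimethoxybenzyl]-5-methoxybenzaldehyde; 13 N,N'-fumaroylbis[(2R)-bornane-10,2-sultam]
Product: 15 N,N'-{[(1S,2R,3S,4S)-7-(benzyloxy)-1-[4-(benzyloxy)-3,5-dimethoxyphenyl]-4-hydroxy-6-methoxy-1,2,3,4-tetrahydronaphthalene-2,3-diyl]dicarbonyl}bis[(2R)-bornane-10,2-sultam] (1,2-trans, 2,3-trans, 3,4-cis), via (E,E)-hydroxy-o-quinodimethane 14 (not isolated)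
Conditions: hν (365 nm), 13 (1.2 equiv), degassed toluene–CH2Cl2, 20 °C
Reagents that add atoms: none
Why: Excitation of the aryl aldehyde and 1,5-hydrogen transfer from the doubly benzylic CH2 to the carbonyl oxygen dearomatise ring A to the (E,E)-hydroxy-o-quinodimethane 14, whose rearomatisation drives a concerted suprafacial [4+2] cycloaddition with the E-alkene of 13 that forms C4–C3 and C1–C2 together. The closest known reaction type is the photoenolisation/Diels–Alder reaction of 2-alkylbenzaldehydes (here a 2-benzylbenzaldehyde) with fumaric acid derivatives. Ring B is closed as a six-membered ring by this intermolecular [π4s+π2s] cycloaddition across the two exocyclic carbons of ring A. The 2,3-trans relationship comes from the E geometry of the fumaroyl unit, while the 3,4-cis and 1,2-trans relationships should follow from the (E,E) diene (OH and aryl both outside) and endo placement of the acyl group next to the hydroxyl-bearing terminus, reinforced by an O–H···O=C hydrogen bond, which forces the other acyl group exo and trans to the C1 aryl group. The absolute configuration is set by the two sultam units, which in their anti, s-cis conformation should expose the Cα-re face at both alkene carbons and so give the C2/C3 configuration that becomes 2R,3R in the target and, through the relative control, 1S. The step needs trapping of the E-enol, endo/exo control and π-facial control: the Z-enol simply reverts to 9, the C4 hydroxyl directs the endo mode, the C2-symmetric dienophile removes any regiochemical issue, and the crystalline adduct should allow minor isomers to be removed.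

**Step 8**
Reactants: 15 cycloadduct (bis-acyl sultam)
Product: 16 [(1S,2R,3R,4S)-7-(benzyloxy)-1-[4-(benzyloxy)-3,5-dimethoxyphenyl]-4-hydroxy-6-methoxy-1,2,3,4-tetrahydronaphthalene-2,3-diyl]dimethanol
Conditions: LiAlH4, THF, 0 to 20 °C; H2O
Reagents that add atoms: none
Why: Hydride reduction of N-acyl sultams (standard reductive auxiliary cleavage) should give both primary alcohols without touching the ring stereocentres, and the sultam is recovered.

**Step 9**
Reactants: 16 triol
Product: 17 [(1S,2R,3R,4S)-4-acetoxy-7-(benzyloxy)-1-[4-(benzyloxy)-3,5-dimethoxyphenyl]-6-methoxy-1,2,3,4-tetrahydronaphthalene-2,3-diyl]bis(methylene) diacetate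
Conditions: Ac2O, pyridine, 4-(dimethylamino)pyridine (cat.), CH2Cl2, 20 °C
Reagents that add atoms: acetic anhydride, CC(=O)OC(C)=O
Why: Nucleophile-catalysed acetylation should esterify all three hydroxyl groups, and the benzylic C4 acetate is a better leaving group than the alcohol for the final hydrogenolysis.

**Step 10**
Reactants: 17 triacetate
Product: 18 [(1S,2R,3R)-7-hydroxy-1-(4-hydroxy-3,5-dimethoxyphenyl)-6-methoxy-1,2,3,4-tetrahydronaphthalene-2,3-diyl]bis(methylene) diacetate (target)
Conditions: H2 (1 atm), 10% Pd/C, EtOAc–AcOH, 20 °C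
Reagents that add atoms: none
Why: Catalytic hydrogenolysis should cleave both aryl benzyl ethers and the benzylic C4–O bond (activated by the para oxygen on ring A), turning C4 into CH2 while the primary acetates and C1–C3 are untouched.

**Compound list**
1 | 2-bromo-5-hydroxy-4-methoxybenzaldehyde | COc1cc(Br)c(C=O)cc1O | starting material
2 | 5-(benzyloxy)-2-bromo-4-methoxybenzaldehyde | COc1cc(Br)c(C=O)cc1OCc1ccccc1 | intermediate
3 | 4-bromo-2,6-dimethoxyphenol | COc1cc(Br)cc(OC)c1O | starting material
4 | 2-(benzyloxy)-5-bromo-1,3-dimethoxybenzene | COc1cc(Br)cc(OC)c1OCc1ccccc1 | intermediate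
5 | [4-(benzyloxy)-3,5-dimethoxyphenyl]magnesium bromide | COc1cc([Mg]Br)cc(OC)c1OCc1ccccc1 | intermediate
6 | racemic [5-(benzyloxy)-2-bromo-4-methoxyphenyl][4-(benzyloxy)-3,5-dimethoxyphenyl]methanol | COc1cc(Br)c(cc1OCc1ccccc1)C(O)c1cc(OC)c(OCc2ccccc2)c(OC)c1 | intermediate
7 | 2-(benzyloxy)-5-[5-(benzyloxy)-2-bromo-4-methoxybenzyl]-1,3-dimethoxybenzene | COc1cc(Br)c(cc1OCc1ccccc1)Cc1cc(OC)c(OCc2ccccc2)c(OC)c1 | intermediate
8 | {4-(benzyloxy)-2-[4-(benzyloxy)-3,5-dimethoxybenzyl]-5-methoxyphenyl}lithium | COc1cc([Li])c(cc1OCc1ccccc1)Cc1cc(OC)c(OCc2ccccc2)c(OC)c1 | intermediate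
9 | 4-(benzyloxy)-2-[4-(benzyloxy)-3,5-dimethoxybenzyl]-5-methoxybenzaldehyde | COc1cc(C=O)c(cc1OCc1ccccc1)Cc1cc(OC)c(OCc2ccccc2)c(OC)c1 | intermediate
10 | (2R)-bornane-10,2-sultam [(1S)-(−)-2,10-camphorsultam] | N1[C@@H]2C[C@H]3CC[C@]2(CS1(=O)=O)C3(C)C | starting material
11 | fumaryl chloride [(E)-but-2-enedioyl dichloride] | O=C(Cl)/C=C/C(Cl)=O | starting material
12 | sodium salt of (2R)-bornane-10,2-sultam | [Na+].[N-]1[C@@H]2C[C@H]3CC[C@]2(CS1(=O)=O)C3(C)C | intermediate
13 | N,N'-fumaroylbis[(2R)-bornane-10,2-sultam] | O=C(/C=C/C(=O)N1[C@@H]2C[C@H]3CC[C@]2(CS1(=O)=O)C3(C)C)N1[C@@H]2C[C@H]3CC[C@]2(CS1(=O)=O)C3(C)C | intermediate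
14 | (E,E)-hydroxy-o-quinodimethane (photoenol of 9; OH and aryl both outside) | O/C=C1\C=C(OC)C(OCc2ccccc2)=C/C1=C\c1cc(OC)c(OCc2ccccc2)c(OC)c1 | intermediate
15 | (1S,2R,3S,4S)-cycloadduct, bis-acyl sultam, 4-hydroxy (1,2-trans, 2,3-trans, 3,4-cis) | COc1cc2c(cc1OCc1ccccc1)[C@H](c1cc(OC)c(OCc3ccccc3)c(OC)c1)[C@@H](C(=O)N1[C@@H]3C[C@H]4CC[C@]3(CS1(=O)=O)C4(C)C)[C@H](C(=O)N1[C@@H]3C[C@H]4CC[C@]3(CS1(=O)=O)C4(C)C)[C@@H]2O | intermediate
16 | (1S,2R,3R,4S)-triol | COc1cc2c(cc1OCc1ccccc1)[C@H](c1cc(OC)c(OCc3ccccc3)c(OC)c1)[C@@H](CO)[C@H](CO)[C@@H]2O | intermediate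
17 | (1S,2R,3R,4S)-triacetate | COc1cc2c(cc1OCc1ccccc1)[C@H](c1cc(OC)c(OCc3ccccc3)c(OC)c1)[C@@H](COC(C)=O)[C@H](COC(C)=O)[C@@H]2OC(C)=O | intermediate
18 | [(1S,2R,3R)-7-hydroxy-1-(4-hydroxy-3,5-dimethoxyphenyl)-6-methoxy-1,2,3,4-tetrahydronaphthalene-2,3-diyl]bis(methylene) diacetate | COc1cc2c(cc1O)[C@H](c1cc(OC)c(O)c(OC)c1)[C@@H](COC(C)=O)[C@H](COC(C)=O)C2 | target

**Total step count:** 10. **Longest linear sequence:** 8 (steps 1, 3, 4, 5, 7, 8, 9, 10); steps 2 and 6 are side branches.

**Steps most likely to fail**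

Step 7. The short-lived photoenol may revert to 9 faster than the hindered diimide traps it, the excited aldehyde may be quenched by the electron-rich ring C, or the alkene faces may be poorly discriminated. The fallback sets out from 9 and moves stereocontrol from the auxiliary to a chiral titanium template. Aldehyde 9 and dimethyl fumarate would be irradiated at 365 nm with stoichiometric Ti(OiPr)4 and a TADDOL diol ligand (enantiomer chosen in a test run), the titanium dienolate holding photoenol and dienophile together. This should give dimethyl (1S,2R,3S,4S)-7-(benzyloxy)-1-[4-(benzyloxy)-3,5-dimethoxyphenyl]-4-hydroxy-6-methoxy-1,2,3,4-tetrahydronaphthalene-2,3-dicarboxylate F1, and LiAlH4 reduction of F1 comes back to the route at triol 16.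

Step 8. The C4 alkoxide formed under hydride may trigger retro-aldol cleavage of the C3–C4 bond or epimerisation next to the imide before reduction is complete. The fallback sets out from 15 and protects the aldol oxygen first. Silylation with tBuMe2SiOSO2CF3 and 2,6-lutidine should give the C4 tert-butyldimethylsilyl ether of the cycloadduct F2. LiAlH4 reduction then gives [(1S,2R,3R,4S)-7-(benzyloxy)-1-[4-(benzyloxy)-3,5-dimethoxyphenyl]-4-[(tert-butyldimethylsilyl)oxy]-6-methoxy-1,2,3,4-tetrahydronaphthalene-2,3-diyl]dimethanol F3, and Bu4NF in THF comes back to the route at triol 16.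

Step 10. On the catalyst, loss of acetic acid across C3–C4 may precede C–O hydrogenolysis, and hydrogenation of the resulting alkene would scramble C3; alternatively the benzylic C–O bond may be cleaved incompletely. The fallback sets out from 17 and separates the two events. Ionic hydrogenation with Et3SiH and BF3·OEt2 in CH2Cl2 at −40 °C (hydride capture of the C4 cation) should give [(1S,2R,3R)-7-(benzyloxy)-1-[4-(benzyloxy)-3,5-dimethoxyphenyl]-6-methoxy-1,2,3,4-tetrahydronaphthalene-2,3-diyl]bis(methylene) diacetate F4. Hydrogenolysis of the two benzyl ethers of F4 (H2, Pd/C, EtOAc) comes back to the route at target 18.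

**Further compounds**
F1 | step 7 | dimethyl (1S,2R,3S,4S)-7-(benzyloxy)-1-[4-(benzyloxy)-3,5-dimethoxyphenyl]-4-hydroxy-6-methoxy-1,2,3,4-tetrahydronaphthalene-2,3-dicarboxylate | COc1cc2c(cc1OCc1ccccc1)[C@H](c1cc(OC)c(OCc3ccccc3)c(OC)c1)[C@@H](C(=O)OC)[C@H](C(=O)OC)[C@@H]2O
F2 | step 8 | C4 tert-butyldimethylsilyl ether of cycloadduct 15 | COc1cc2c(cc1OCc1ccccc1)[C@H](c1cc(OC)c(OCc3ccccc3)c(OC)c1)[C@@H](C(=O)N1[C@@H]3C[C@H]4CC[C@]3(CS1(=O)=O)C4(C)C)[C@H](C(=O)N1[C@@H]3C[C@H]4CC[C@]3(CS1(=O)=O)C4(C)C)[C@@H]2O[Si](C)(C)C(C)(C)C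
F3 | step 8 | [(1S,2R,3R,4S)-7-(benzyloxy)-1-[4-(benzyloxy)-3,5-dimethoxyphenyl]-4-[(tert-butyldimethylsilyl)oxy]-6-methoxy-1,2,3,4-tetrahydronaphthalene-2,3-diyl]dimethanol | COc1cc2c(cc1OCc1ccccc1)[C@H](c1cc(OC)c(OCc3ccccc3)c(OC)c1)[C@@H](CO)[C@H](CO)[C@@H]2O[Si](C)(C)C(C)(C)C
F4 | step 10 | [(1S,2R,3R)-7-(benzyloxy)-1-[4-(benzyloxy)-3,5-dimethoxyphenyl]-6-methoxy-1,2,3,4-tetrahydronaphthalene-2,3-diyl]bis(methylene) diacetate | COc1cc2c(cc1OCc1ccccc1)[C@H](c1cc(OC)c(OCc3ccccc3)c(OC)c1)[C@@H](COC(C)=O)[C@H](COC(C)=O)C2
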